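The route rests on cutting the trans-decalin at C5–C10 and C8–C9. Quaternary C10, flanked by the methines C5 and C9, becomes the β-carbon of an (E)-3-methyl enoate (C9=C10, C11 as ester), and C5=C6–C7=C8 becomes a 2-silyloxydiene held to it by the C1–C4 chain, which already carries C3 and C4. One thermal intramolecular [4+2] closes rings A and B together, sets C5, C9 and C10, and leaves an enol ether at C7 and an ester at C11 for the C8 methylene, the C7 carbinol and the butenolide arm. The precursor is an acyclic triene whose 3,19-diol is masked as two separate silyl ethers.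

Key step: step 8

Remark: labdane numbering is used for all locants (C18 methyl and C19 CH2O on C4, C20 methyl on C10, C11 on C9, C17 on C8); TBS = tert-butyldimethylsilyl; in every bicyclic compound the ring fusion is trans, with C20, C19, C11 and the C3 and C7 oxygens on one face and H5 and H9 on the other; organometallic and enolate species formed in situ are treated as reagent states and are not numbered.

Step 1
Reactants: 1 but-3-enylmagnesium bromide; 2 methyl but-2-ynoate
Product: 3 methyl (2E)-3-methylhepta-2,6-dienoate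
Conditions: CuBr·SMe2 (1.1 equiv), THF, −78 °C; then 2, −78 °C; aq NH4Cl at −78 °C
Reagents that add atoms: none
Why: Syn carbocupration (organocopper conjugate addition) of the ynoate followed by cold protonation puts the butenyl chain trans to the ester, so the (E)-3-methyl enoate that later serves as the C9=C10 dienophile with C20 should form as one geometric isomer.

Step 2
Reactants: 3 methyl (2E)-3-methylhepta-2,6-dienoate
Product: 5 methyl (2E)-3-methyl-6-oxohex-2-enoate, via ozonide 4 (not isolated)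
Conditions: O3, CH2Cl2, −78 °C (Sudan III end point); then PPh3, −78 °C → rt
Reagents that add atoms: ozone, [O-][O+]=O
Why: Reductive ozonolysis, in which the isolated monosubstituted alkene is consumed far faster than the electron-poor trisubstituted enoate, so titration to the indicator end point should give only the C3 aldehyde.

Step 3
Reactants: 5 methyl (2E)-3-methyl-6-oxohex-2-enoate; 6 2-methyl-2-vinyloxirane (racemic, excess)
Product: 7 methyl (2E,6R,7R)-6-hydroxy-7-(hydroxymethyl)-3,7-dimethylnona-2,8-dienoate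
Conditions: π-allyliridium C,O-benzoate catalyst from [Ir(cod)Cl]2, Tol-BINAP (antipode that gives 6R,7R), 4-cyano-3-nitrobenzoic acid and allyl acetate (5 mol%), K3PO4 (5 mol%), i-PrOH (2 equiv), THF, 60 °C
Reagents that add atoms: none
Why: Iridium-catalysed transfer-hydrogenative carbonyl tert-(hydroxy)prenylation (Krische), in which the (E)-σ-allyliridium formed from the vinyl epoxide adds to the aldehyde through a closed chair transition state, setting the C3 carbinol and quaternary C4 with the hydroxyl anti to the hydroxymethyl, while the chiral bisphosphine selects the aldehyde face that gives 3R,4R.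

Step 4
Reactants: 7 methyl (2E,6R,7R)-6-hydroxy-7-(hydroxymethyl)-3,7-dimethylnona-2,8-dienoate
Product: 8 methyl (2E,6R,7R)-6-(TBSO)-7-[(TBSO)methyl]-3,7-dimethylnona-2,8-dienoate
Conditions: TBSOTf (2.5 equiv), 2,6-lutidine, CH2Cl2, −78 °C → rt
Reagents that add atoms: tert-butyldimethylsilyl triflate, CC(C)(C)[Si](C)(C)OS(=O)(=O)C(F)(F)F
Why: Silyl triflate silylation of both hydroxyls; separate ethers are preferred to a cyclic acetal because a 3,19-dioxane would be most relaxed with the C2 chain equatorial on the acetal ring, the arrangement that corresponds to an axial C3–O in the later cyclisation chair.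

Step 5
Reactants: 8 methyl (2E,6R,7R)-6-(TBSO)-7-[(TBSO)methyl]-3,7-dimethylnona-2,8-dienoate
Product: 10 methyl (2E,6R,7R)-6-(TBSO)-7-[(TBSO)methyl]-3,7-dimethyl-8-oxooct-2-enoate, via ozonide 9 (not isolated)
Conditions: O3, CH2Cl2, −78 °C (Sudan III end point); then PPh3, −78 °C → rt
Reagents that add atoms: ozone, [O-][O+]=O
Why: Reductive ozonolysis, again selective for the vinyl group over the conjugated enoate, gives the non-enolisable C5 aldehyde without touching C3 or C4.

Step 6
Reactants: 10 methyl (2E,6R,7R)-6-(TBSO)-7-[(TBSO)methyl]-3,7-dimethyl-8-oxooct-2-enoate; 11 dimethyl (2-oxopropyl)phosphonate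
Product: 12 methyl (2E,6R,7R,8E)-6-(TBSO)-7-[(TBSO)methyl]-3,7-dimethyl-10-oxoundeca-2,8-dienoate
Conditions: 11, NaH, THF, 0 °C; then 10, 0 → 50 °C
Reagents that add atoms: none
Why: Horner–Wadsworth–Emmons olefination with a β-ketophosphonate, which should give the (E)-enone (C5=C6, C7=O, C8) because the stabilised anion adds reversibly and the aldehyde has no α-hydrogen to lose.

Step 7
Reactants: 12 methyl (2E,6R,7R,8E)-6-(TBSO)-7-[(TBSO)methyl]-3,7-dimethyl-10-oxoundeca-2,8-dienoate
Product: 13 methyl (2E,6R,7R,8E)-6,10-bis(TBSO)-7-[(TBSO)methyl]-3,7-dimethylundeca-2,8,10-trienoate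
Conditions: TBSOTf (1.2 equiv), Et3N, CH2Cl2, −78 → 0 °C; Et3N-deactivated silica
Reagents that add atoms: tert-butyldimethylsilyl triflate, CC(C)(C)[Si](C)(C)OS(=O)(=O)C(F)(F)F
Why: Soft enolisation and O-silylation of the methyl ketone, which can only enolise toward C8 and so gives the 2-silyloxydiene, while the ester and the enoate γ-hydrogens are not acidic enough to react.

Step 8
Reactants: 13 methyl (2E,6R,7R,8E)-6,10-bis(TBSO)-7-[(TBSO)methyl]-3,7-dimethylundeca-2,8,10-trienoate
Product: 14 methyl 3,7-bis(TBSO)-4-[(TBSO)methyl]-4,10-dimethyl-trans-octal-6-ene-9-carboxylate (3R,4R,5S,9R,10R)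
Conditions: PhMe (0.01 M), BHT, Et3N (trace), sealed tube, 200 °C
Reagents that add atoms: none
Why: Thermal, concerted but asynchronous intramolecular Diels–Alder reaction of a 1,7,9-decatriene (closest known type: cyclisation of terminally activated decatrienoates carrying a silyl dienol ether to angular-methyl trans-decalins); no Lewis acid is used because the tether forces C8, the nucleophilic diene terminus, onto the ester α-carbon C9, so acid would only open Mukaiyama–Michael and desilylation pathways. Ring A closes as the tether ring through the C5–C10 bond (six-membered, fused mode, chair-like four-carbon tether C1–C4), and ring B is the new cyclohexene made from both σ-bonds (C5–C10, C8–C9), its C6=C7 enol ether marking C7 for oxygen. C9 and C10 follow from the (E)-enoate by suprafacial addition (C20 cis to the ester), and C5 follows from the ester-endo, tether-anti transition state, which gives the trans ring fusion, whereas the cis-fused alternative must fold the tether under the diene and press the disubstituted C4 against C6–H and C20. The absolute sense of all three centres is relayed from C3/C4: in the chair-like tether the C3–OTBS sits equatorial and C19 axial, which exposes the required diene face. The step therefore needs endo/exo and diene-face selectivity; the first is secured by the endo ester and the quaternary C4, the second only by the equatorial preference of C3–O, which is why the diol is not tied into an acetal. High dilution, BHT and a trace of amine protect the triene and the enol ether at this temperature.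

Step 9
Reactants: 14 methyl 3,7-bis(TBSO)-4-[(TBSO)methyl]-4,10-dimethyl-trans-octal-6-ene-9-carboxylate
Product: 15 methyl 3-(TBSO)-4-[(TBSO)methyl]-4,10-dimethyl-7-oxo-trans-decalin-9-carboxylate
Conditions: TBAF (1.1 equiv), AcOH (1.1 equiv), THF, −40 → 0 °C
Reagents that add atoms: none
Why: Fluoride-induced cleavage of the silyl enol ether, which is much faster than cleavage of the hindered alkyl silyl ethers at low temperature, with the acetic acid buffer protonating the enolate at C6 without epimerising C5 or C9.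

Step 10
Reactants: 15 methyl 3-(TBSO)-4-[(TBSO)methyl]-4,10-dimethyl-7-oxo-trans-decalin-9-carboxylate
Product: 18 methyl 3-(TBSO)-4-[(TBSO)methyl]-4,10-dimethyl-8-methylidene-7-oxo-trans-decalin-9-carboxylate, via Mannich base 16 (not isolated), via ammonium iodide 17 (not isolated)
Conditions: LiHMDS (1.05 equiv), THF, −78 °C; Me2N=CH2+ I−, −78 °C → rt; then MeI, CH2Cl2, rt; then aq NaHCO3, rt
Reagents that add atoms: Eschenmoser's salt (N,N-dimethylmethyleneiminium iodide), C=[N+](C)C.[I-]
Why: Mannich-type α-methylenation with Eschenmoser's salt followed by quaternisation and E1cB elimination; the lithium amide should remove a C8 proton because C6 is shielded by the axial C19 and C20 groups and C8 is acidified by the adjacent ester-bearing carbon, and the mild bicarbonate elimination should not move the new alkene.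

Step 11
Reactants: 18 methyl 3-(TBSO)-4-[(TBSO)methyl]-4,10-dimethyl-8-methylidene-7-oxo-trans-decalin-9-carboxylate
Product: 19 methyl (7R)-7-hydroxy-3-(TBSO)-4-[(TBSO)methyl]-4,10-dimethyl-8-methylidene-trans-decalin-9-carboxylate
Conditions: NaBH4, CeCl3·7H2O, MeOH, −78 °C
Reagents that add atoms: none
Why: Luche 1,2-reduction of the enone, in which hydride enters along the axial direction on the face of H5 and H9, away from the axial C20 methyl, giving the equatorial C7 alcohol cis to C20 (7R).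

Step 12
Reactants: 19 methyl (7R)-7-hydroxy-3-(TBSO)-4-[(TBSO)methyl]-4,10-dimethyl-8-methylidene-trans-decalin-9-carboxylate
Product: 20 methyl 3,7-bis(TBSO)-4-[(TBSO)methyl]-4,10-dimethyl-8-methylidene-trans-decalin-9-carboxylate
Conditions: TBSOTf, 2,6-lutidine, CH2Cl2, −78 → 0 °C
Reagents that add atoms: tert-butyldimethylsilyl triflate, CC(C)(C)[Si](C)(C)OS(=O)(=O)C(F)(F)F
Why: Silyl triflate silylation of the secondary allylic alcohol, so that the later iodination and enolate steps meet no free hydroxyl.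

Step 13
Reactants: 20 methyl 3,7-bis(TBSO)-4-[(TBSO)methyl]-4,10-dimethyl-8-methylidene-trans-decalin-9-carboxylate
Product: 21 [3,7-bis(TBSO)-4-[(TBSO)methyl]-4,10-dimethyl-8-methylidene-trans-decalin-9-yl]methanol
Conditions: DIBAL-H (3 equiv), CH2Cl2, −78 → 0 °C; Rochelle salt
Reagents that add atoms: none
Why: Hydride reduction of the ester with DIBAL-H, a non-basic reagent that leaves the β,γ-unsaturated arrangement and the silyl ethers untouched.

Step 14
Reactants: 21 [3,7-bis(TBSO)-4-[(TBSO)methyl]-4,10-dimethyl-8-methylidene-trans-decalin-9-yl]methanol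
Product: 22 9-(iodomethyl)-3,7-bis(TBSO)-4-[(TBSO)methyl]-4,10-dimethyl-8-methylidene-trans-decalin
Conditions: PPh3, I2, imidazole, CH2Cl2, 0 °C → rt
Reagents that add atoms: iodine, II
Why: Appel-type iodination by SN2 displacement of the oxyphosphonium at the primary C11, the only free hydroxyl in the molecule.

Step 15
Reactants: 22 9-(iodomethyl)-3,7-bis(TBSO)-4-[(TBSO)methyl]-4,10-dimethyl-8-methylidene-trans-decalin; 23 α-methylene-γ-butyrolactone (5 equiv)
Product: 24 3-[2-(3,7-bis(TBSO)-4-[(TBSO)methyl]-4,10-dimethyl-8-methylidene-trans-decalin-9-yl)ethyl]dihydrofuran-2(3H)-one (C13 epimers)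
Conditions: Bu3SnH (syringe pump), AIBN, PhH, 80 °C
Reagents that add atoms: none
Why: Giese radical conjugate addition, in which the primary C11 radical adds to the unsubstituted terminus of the acceptor alkene faster than it is reduced when the lactone is in excess and the hydride is added slowly, forming C11–C12; the C13 centre forms unselectively and is removed in the next step.

Step 16
Reactants: 24 3-[2-(3,7-bis(TBSO)-4-[(TBSO)methyl]-4,10-dimethyl-8-methylidene-trans-decalin-9-yl)ethyl]dihydrofuran-2(3H)-one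
Product: 27 3-[2-(3,7-bis(TBSO)-4-[(TBSO)methyl]-4,10-dimethyl-8-methylidene-trans-decalin-9-yl)ethyl]furan-2(5H)-one, via selenide 25 (not isolated), via selenoxide 26 (not isolated)
Conditions: LDA, THF, −78 °C; PhSeBr, −78 °C; then 30% H2O2, pyridine, CH2Cl2, 0 °C → rt
Reagents that add atoms: none
Why: α-Selenenylation of the lactone enolate followed by oxidation and selenoxide syn-elimination, which in simple γ-butyrolactones with a ring β-hydrogen syn to selenium runs into the ring and should give the endocyclic C13=C14 butenolide.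

Step 17
Reactants: 27 3-[2-(3,7-bis(TBSO)-4-[(TBSO)methyl]-4,10-dimethyl-8-methylidene-trans-decalin-9-yl)ethyl]furan-2(5H)-one
Product: 28 target CNP0280530.1 (3R,4R,5S,7R,9S,10S)
Conditions: HF·pyridine, pyridine, THF, 0 °C → rt
Reagents that add atoms: none
Why: Fluoride desilylation with buffered HF·pyridine removes the three silyl ethers under weakly acidic conditions that spare the butenolide and the allylic alcohol and alter no stereocentre.

Compound list
1 | but-3-enylmagnesium bromide (THF solution) | C=CCC[Mg]Br | starting material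
2 | methyl but-2-ynoate | CC#CC(=O)OC | starting material
3 | methyl (2E)-3-methylhepta-2,6-dienoate | C=CCC/C(C)=C/C(=O)OC | intermediate
4 | ozonide of 3, methyl (2E)-3-methyl-5-(1,2,4-trioxolan-3-yl)pent-2-enoate | COC(=O)/C=C(C)/CCC1OCOO1 | intermediate (not isolated)
5 | methyl (2E)-3-methyl-6-oxohex-2-enoate | COC(=O)/C=C(C)/CCC=O | intermediate
6 | 2-methyl-2-vinyloxirane (isoprene monoxide, racemic) | CC1(C=C)CO1 | starting material
7 | methyl (2E,6R,7R)-6-hydroxy-7-(hydroxymethyl)-3,7-dimethylnona-2,8-dienoate (3R,4R in labdane numbering) | C=C[C@](C)(CO)[C@H](O)CC/C(C)=C/C(=O)OC | intermediate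
8 | methyl (2E,6R,7R)-6-(TBSO)-7-[(TBSO)methyl]-3,7-dimethylnona-2,8-dienoate | C=C[C@](C)(CO[Si](C)(C)C(C)(C)C)[C@H](O[Si](C)(C)C(C)(C)C)CC/C(C)=C/C(=O)OC | intermediate
9 | ozonide of 8 (vinyl group converted into a 1,2,4-trioxolan-3-yl ring, C3 and C4 unchanged) | O1COOC1[C@](C)(CO[Si](C)(C)C(C)(C)C)[C@H](O[Si](C)(C)C(C)(C)C)CC/C(C)=C/C(=O)OC | intermediate (not isolated)
10 | methyl (2E,6R,7R)-6-(TBSO)-7-[(TBSO)methyl]-3,7-dimethyl-8-oxooct-2-enoate | O=C[C@](C)(CO[Si](C)(C)C(C)(C)C)[C@H](O[Si](C)(C)C(C)(C)C)CC/C(C)=C/C(=O)OC | intermediate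
11 | dimethyl (2-oxopropyl)phosphonate | CC(=O)CP(=O)(OC)OC | starting material
12 | methyl (2E,6R,7R,8E)-6-(TBSO)-7-[(TBSO)methyl]-3,7-dimethyl-10-oxoundeca-2,8-dienoate | CC(=O)/C=C/[C@](C)(CO[Si](C)(C)C(C)(C)C)[C@H](O[Si](C)(C)C(C)(C)C)CC/C(C)=C/C(=O)OC | intermediate
13 | methyl (2E,6R,7R,8E)-6,10-bis(TBSO)-7-[(TBSO)methyl]-3,7-dimethylundeca-2,8,10-trienoate (cycloaddition precursor) | C=C(O[Si](C)(C)C(C)(C)C)/C=C/[C@](C)(CO[Si](C)(C)C(C)(C)C)[C@H](O[Si](C)(C)C(C)(C)C)CC/C(C)=C/C(=O)OC | intermediate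
14 | methyl 3,7-bis(TBSO)-4-[(TBSO)methyl]-4,10-dimethyl-trans-octal-6-ene-9-carboxylate (3R,4R,5S,9R,10R; C6=C7 silyl enol ether, C20 cis to the ester) | C1C(O[Si](C)(C)C(C)(C)C)=C[C@@H]2[C@](C)(CO[Si](C)(C)C(C)(C)C)[C@H](O[Si](C)(C)C(C)(C)C)CC[C@@]2(C)[C@@H]1C(=O)OC | intermediate
15 | methyl 3-(TBSO)-4-[(TBSO)methyl]-4,10-dimethyl-7-oxo-trans-decalin-9-carboxylate | O=C1C[C@@H]2[C@](C)(CO[Si](C)(C)C(C)(C)C)[C@H](O[Si](C)(C)C(C)(C)C)CC[C@@]2(C)[C@H](C(=O)OC)C1 | intermediate
16 | Mannich base, 8-[(dimethylamino)methyl] derivative of 15 (C8 epimers) | O=C1C[C@@H]2[C@](C)(CO[Si](C)(C)C(C)(C)C)[C@H](O[Si](C)(C)C(C)(C)C)CC[C@@]2(C)[C@H](C(=O)OC)C1CN(C)C | intermediate (not isolated)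
17 | ammonium iodide, 8-[(trimethylammonio)methyl] derivative of 15 | O=C1C[C@@H]2[C@](C)(CO[Si](C)(C)C(C)(C)C)[C@H](O[Si](C)(C)C(C)(C)C)CC[C@@]2(C)[C@H](C(=O)OC)C1C[N+](C)(C)C.[I-] | intermediate (not isolated)
18 | methyl 3-(TBSO)-4-[(TBSO)methyl]-4,10-dimethyl-8-methylidene-7-oxo-trans-decalin-9-carboxylate | O=C1C[C@@H]2[C@](C)(CO[Si](C)(C)C(C)(C)C)[C@H](O[Si](C)(C)C(C)(C)C)CC[C@@]2(C)[C@H](C(=O)OC)C1=C | intermediate
19 | methyl (7R)-7-hydroxy-3-(TBSO)-4-[(TBSO)methyl]-4,10-dimethyl-8-methylidene-trans-decalin-9-carboxylate (7-OH equatorial, cis to C20) | C=C1[C@H](O)C[C@@H]2[C@](C)(CO[Si](C)(C)C(C)(C)C)[C@H](O[Si](C)(C)C(C)(C)C)CC[C@@]2(C)[C@@H]1C(=O)OC | intermediate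
20 | methyl 3,7-bis(TBSO)-4-[(TBSO)methyl]-4,10-dimethyl-8-methylidene-trans-decalin-9-carboxylate | C=C1[C@H](O[Si](C)(C)C(C)(C)C)C[C@@H]2[C@](C)(CO[Si](C)(C)C(C)(C)C)[C@H](O[Si](C)(C)C(C)(C)C)CC[C@@]2(C)[C@@H]1C(=O)OC | intermediate
21 | [3,7-bis(TBSO)-4-[(TBSO)methyl]-4,10-dimethyl-8-methylidene-trans-decalin-9-yl]methanol (C11 alcohol) | C=C1[C@H](O[Si](C)(C)C(C)(C)C)C[C@@H]2[C@](C)(CO[Si](C)(C)C(C)(C)C)[C@H](O[Si](C)(C)C(C)(C)C)CC[C@@]2(C)[C@@H]1CO | intermediate
22 | 9-(iodomethyl)-3,7-bis(TBSO)-4-[(TBSO)methyl]-4,10-dimethyl-8-methylidene-trans-decalin (C11 iodide) | C=C1[C@H](O[Si](C)(C)C(C)(C)C)C[C@@H]2[C@](C)(CO[Si](C)(C)C(C)(C)C)[C@H](O[Si](C)(C)C(C)(C)C)CC[C@@]2(C)[C@@H]1CI | intermediate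
23 | α-methylene-γ-butyrolactone (3-methylidenedihydrofuran-2(3H)-one) | C=C1CCOC1=O | starting material
24 | saturated lactone, 3-[2-(decalin-9-yl)ethyl]dihydrofuran-2(3H)-one with the decalin of 22 (C13 epimers) | C=C1[C@H](O[Si](C)(C)C(C)(C)C)C[C@@H]2[C@](C)(CO[Si](C)(C)C(C)(C)C)[C@H](O[Si](C)(C)C(C)(C)C)CC[C@@]2(C)[C@@H]1CCC1CCOC1=O | intermediate
25 | α-phenylselanyl lactone derived from 24 | C=C1[C@H](O[Si](C)(C)C(C)(C)C)C[C@@H]2[C@](C)(CO[Si](C)(C)C(C)(C)C)[C@H](O[Si](C)(C)C(C)(C)C)CC[C@@]2(C)[C@@H]1CCC1([Se]c2ccccc2)CCOC1=O | intermediate (not isolated)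
26 | selenoxide of 25 | C=C1[C@H](O[Si](C)(C)C(C)(C)C)C[C@@H]2[C@](C)(CO[Si](C)(C)C(C)(C)C)[C@H](O[Si](C)(C)C(C)(C)C)CC[C@@]2(C)[C@@H]1CCC1([Se](=O)c2ccccc2)CCOC1=O | intermediate (not isolated)
27 | 3,7,19-tris-O-TBS ether of the target (3-substituted furan-2(5H)-one) | C=C1[C@H](O[Si](C)(C)C(C)(C)C)C[C@@H]2[C@](C)(CO[Si](C)(C)C(C)(C)C)[C@H](O[Si](C)(C)C(C)(C)C)CC[C@@]2(C)[C@@H]1CCC1=CCOC1=O | intermediate
28 | CNP0280530.1, 3-{2-[(1S,3R,4aS,5R,6R,8aS)-3,6-dihydroxy-5-(hydroxymethyl)-5,8a-dimethyl-2-methylidenedecahydronaphthalen-1-yl]ethyl}furan-2(5H)-one | C=C1[C@H](O)C[C@@H]2[C@](C)(CO)[C@H](O)CC[C@@]2(C)[C@@H]1CCC1=CCOC1=O | target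

Total step count: 17. Longest linear sequence: 17 steps (1 and 2 to 28); all other building blocks are commercial.

Steps most likely to fail

Step 8. The cycloaddition may be too slow at temperatures the dienol ether survives, because the tether pairs the nucleophilic diene terminus with the ester α-carbon. The two chair-like tether transition states, which differ mainly in an equatorial versus axial C3–O, may also be poorly discriminated, and the endo preference may erode at 200 °C. The fallback sets out from 13 and comes back at 15; it changes the dienophile to an enal, which should cyclise at a much lower temperature with a stronger endo preference. DIBAL-H reduction of the enoate of 13 (CH2Cl2, −78 °C) gives the allylic alcohol F1, and MnO2 oxidation gives the (E)-enal F2. Heating F2 in toluene with BHT at 110–140 °C gives the C9 aldehyde cycloadduct F3. Buffered fluoride (TBAF, AcOH) then gives the keto aldehyde F4, Pinnick oxidation (NaClO2, NaH2PO4, 2-methyl-2-butene) gives the keto acid F5, and TMSCHN2 in MeOH/PhMe gives 15.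

Step 10. Enolisation may go toward C6, or the new exocyclic alkene may migrate into the ring (C8=C9) under the pull of the C9 ester while the ammonium salt is eliminated. The fallback sets out from 14 and comes back at 21; it takes C11 to the alcohol level first, so that H9 is no longer activated. LiAlH4 (Et2O, 0 °C) reduces the ester of 14 with the enol ether intact to the C11 alcohol F6, and PivCl/pyridine gives the pivalate F7. Buffered fluoride gives the keto pivalate F8. The same enolate and Eschenmoser sequence gives the Mannich base F9, the ammonium iodide F10 and the enone pivalate F11. Luche reduction gives the allylic alcohol F12, TBSOTf/2,6-lutidine gives the silyl ether F13, and DIBAL-H removes the pivalate to give 21.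

Step 16. The selenoxide may eliminate toward C12 and give the exocyclic alkylidene lactone, or the selenium oxidant may attack the C8 exocyclic alkene. The fallback sets out from 22 and comes back at 27; it places the leaving group on the radical acceptor, so that the double bond can form in one position only. A Morita–Baylis–Hillman reaction of methyl acrylate with (tert-butyldimethylsilyloxy)acetaldehyde (DABCO) gives the hydroxy acrylate F14. Aqueous HCl/THF removes the silyl group and lactonises it to racemic 4-hydroxy-3-methylidenedihydrofuran-2(3H)-one F15, and Ac2O/pyridine gives the acetate F16. Giese addition of 22 to F16 (Bu3SnH, AIBN, PhH, 80 °C) gives the β-acetoxy lactone F17, and DBU (CH2Cl2, 0 °C) eliminates acetic acid by E1cB to give 27.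

Further compounds
F1 | step 8 | (2E,6R,7R,8E)-6,10-bis(TBSO)-7-[(TBSO)methyl]-3,7-dimethylundeca-2,8,10-trien-1-ol | C=C(O[Si](C)(C)C(C)(C)C)/C=C/[C@](C)(CO[Si](C)(C)C(C)(C)C)[C@H](O[Si](C)(C)C(C)(C)C)CC/C(C)=C/CO
F2 | step 8 | (2E,6R,7R,8E)-6,10-bis(TBSO)-7-[(TBSO)methyl]-3,7-dimethylundeca-2,8,10-trienal | C=C(O[Si](C)(C)C(C)(C)C)/C=C/[C@](C)(CO[Si](C)(C)C(C)(C)C)[C@H](O[Si](C)(C)C(C)(C)C)CC/C(C)=C/C=O
F3 | step 8 | 3,7-bis(TBSO)-4-[(TBSO)methyl]-4,10-dimethyl-trans-octal-6-ene-9-carbaldehyde | C1C(O[Si](C)(C)C(C)(C)C)=C[C@@H]2[C@](C)(CO[Si](C)(C)C(C)(C)C)[C@H](O[Si](C)(C)C(C)(C)C)CC[C@@]2(C)[C@@H]1C=O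
F4 | step 8 | 3-(TBSO)-4-[(TBSO)methyl]-4,10-dimethyl-7-oxo-trans-decalin-9-carbaldehyde | O=C1C[C@@H]2[C@](C)(CO[Si](C)(C)C(C)(C)C)[C@H](O[Si](C)(C)C(C)(C)C)CC[C@@]2(C)[C@H](C=O)C1
F5 | step 8 | 3-(TBSO)-4-[(TBSO)methyl]-4,10-dimethyl-7-oxo-trans-decalin-9-carboxylic acid | O=C1C[C@@H]2[C@](C)(CO[Si](C)(C)C(C)(C)C)[C@H](O[Si](C)(C)C(C)(C)C)CC[C@@]2(C)[C@H](C(=O)O)C1
F6 | step 10 | [3,7-bis(TBSO)-4-[(TBSO)methyl]-4,10-dimethyl-trans-octal-6-en-9-yl]methanol | C1C(O[Si](C)(C)C(C)(C)C)=C[C@@H]2[C@](C)(CO[Si](C)(C)C(C)(C)C)[C@H](O[Si](C)(C)C(C)(C)C)CC[C@@]2(C)[C@@H]1CO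
F7 | step 10 | pivalate of F6 | C1C(O[Si](C)(C)C(C)(C)C)=C[C@@H]2[C@](C)(CO[Si](C)(C)C(C)(C)C)[C@H](O[Si](C)(C)C(C)(C)C)CC[C@@]2(C)[C@@H]1COC(=O)C(C)(C)C
F8 | step 10 | [3-(TBSO)-4-[(TBSO)methyl]-4,10-dimethyl-7-oxo-trans-decalin-9-yl]methyl pivalate | O=C1C[C@@H]2[C@](C)(CO[Si](C)(C)C(C)(C)C)[C@H](O[Si](C)(C)C(C)(C)C)CC[C@@]2(C)[C@H](COC(=O)C(C)(C)C)C1
F9 | step 10 | Mannich base, 8-[(dimethylamino)methyl] derivative of F8 | O=C1C[C@@H]2[C@](C)(CO[Si](C)(C)C(C)(C)C)[C@H](O[Si](C)(C)C(C)(C)C)CC[C@@]2(C)[C@H](COC(=O)C(C)(C)C)C1CN(C)C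
F10 | step 10 | ammonium iodide, 8-[(trimethylammonio)methyl] derivative of F8 | O=C1C[C@@H]2[C@](C)(CO[Si](C)(C)C(C)(C)C)[C@H](O[Si](C)(C)C(C)(C)C)CC[C@@]2(C)[C@H](COC(=O)C(C)(C)C)C1C[N+](C)(C)C.[I-]
F11 | step 10 | [3-(TBSO)-4-[(TBSO)methyl]-4,10-dimethyl-8-methylidene-7-oxo-trans-decalin-9-yl]methyl pivalate | O=C1C[C@@H]2[C@](C)(CO[Si](C)(C)C(C)(C)C)[C@H](O[Si](C)(C)C(C)(C)C)CC[C@@]2(C)[C@H](COC(=O)C(C)(C)C)C1=C
F12 | step 10 | [(7R)-7-hydroxy-3-(TBSO)-4-[(TBSO)methyl]-4,10-dimethyl-8-methylidene-trans-decalin-9-yl]methyl pivalate | C=C1[C@H](O)C[C@@H]2[C@](C)(CO[Si](C)(C)C(C)(C)C)[C@H](O[Si](C)(C)C(C)(C)C)CC[C@@]2(C)[C@@H]1COC(=O)C(C)(C)C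
F13 | step 10 | [3,7-bis(TBSO)-4-[(TBSO)methyl]-4,10-dimethyl-8-methylidene-trans-decalin-9-yl]methyl pivalate | C=C1[C@H](O[Si](C)(C)C(C)(C)C)C[C@@H]2[C@](C)(CO[Si](C)(C)C(C)(C)C)[C@H](O[Si](C)(C)C(C)(C)C)CC[C@@]2(C)[C@@H]1COC(=O)C(C)(C)C
F14 | step 16 | methyl 2-[2-(tert-butyldimethylsilyloxy)-1-hydroxyethyl]acrylate (racemic) | C=C(C(=O)OC)C(O)CO[Si](C)(C)C(C)(C)C
F15 | step 16 | 4-hydroxy-3-methylidenedihydrofuran-2(3H)-one (racemic) | C=C1C(O)COC1=O
F16 | step 16 | 4-methylidene-5-oxotetrahydrofuran-3-yl acetate (racemic) | C=C1C(OC(C)=O)COC1=O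
F17 | step 16 | β-acetoxy lactone, Giese adduct of 22 and F16 (epimers at the lactone carbons) | C=C1[C@H](O[Si](C)(C)C(C)(C)C)C[C@@H]2[C@](C)(CO[Si](C)(C)C(C)(C)C)[C@H](O[Si](C)(C)C(C)(C)C)CC[C@@]2(C)[C@@H]1CCC1C(OC(C)=O)COC1=O
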